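**Assumption:** the target is a planar, achiral flavone with no stereocentre, so there is no enantiomer to select. The only stereo-elements on the way (the E-alkene of 6, the racemic C-2 of 7) are transient and are erased in the last step.

## Retrosynthetic overview

1. 8 ⇒ 5 + 1: the pyranone ring C is closed last by forming the O1–C2 bond (oxa-Michael addition of the 2'-OH onto the enone from a C2–C3 aldol condensation) and is locked by dehydrogenation.
2. 5 ⇒ 3 + acetonitrile: C4–C4a bond by Houben–Hoesch acylation at the resorcinol position that is ortho to one OH and para to the other.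
3. 3 ⇒ 1: the future ring oxygen (C8a–O1) is put in by Dakin oxygen insertion into the aryl–CHO bond, so one aldehyde supplies ring A (after oxidation) and ring B (as bought).
4. Ring order: rings A and B come ready-made in 1; ring C is the only ring formed, in the final step. No protecting groups.

## Route

**Step 1**
Reactants: 1 3-hydroxy-4,5-dimethoxybenzaldehyde
Product: 3 4,5-dimethoxybenzene-1,3-diol, via 3-hydroxy-4,5-dimethoxyphenyl formate 2 (not isolated)
Conditions: 30% aq H2O2 (1.2 equiv), H2SO4 (cat.), MeOH, 20 °C
Reagents that add atoms: hydrogen peroxide, OO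
Why: Acid-catalysed Dakin (Baeyer–Villiger-type) oxidation, in which the perhemiacetal of the aldehyde rearranges with migration of the electron-rich para-methoxy aryl group to give formate 2, which is methanolysed in situ to the phenol.

**Step 2**
Reactants: 3 4,5-dimethoxybenzene-1,3-diol
Product: 5 1-(2,4-dihydroxy-5,6-dimethoxyphenyl)ethan-1-one, via ketiminium chloride 4 (not isolated)
Conditions: MeCN (1.5 equiv), ZnCl2 (0.5 equiv), HCl (g), Et2O, 0 °C; then H2O, 100 °C
Reagents that add atoms: acetonitrile, CC#N; water, O; hydrogen chloride, Cl (counter-ion of 4 only)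
Why: Houben–Hoesch acylation, in which the ZnCl2/HCl-activated nitrile attacks C-6, the only free position ortho to one hydroxyl and para to the other (the resorcinol "4-position"), in preference to C-2 between the two hydroxyls, and the precipitated ketiminium salt 4 cannot be acylated again and hydrolyses to the ketone.

**Step 3**
Reactants: 5 1-(2,4-dihydroxy-5,6-dimethoxyphenyl)ethan-1-one; 1 3-hydroxy-4,5-dimethoxybenzaldehyde
Product: 8 7,5'-dihydroxy-5,6,3',4'-tetramethoxyflavone, via chalcone 6 (not isolated), via flavanone 7 (not isolated)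
Conditions: pyrrolidine (0.5 equiv), DMSO, 60 °C; then AcOH (1 equiv), Pd(TFA)2 (10 mol %), O2 (1 atm), 100 °C
Reagents that add atoms: none
Why: Proposed new method: a one-flask aerobic dehydrogenative oxa-annulation of an unprotected dihydroxyacetophenone with a hydroxybenzaldehyde, in which pyrrolidine (iminium/enamine catalysis, Kabbe-type) gives the E-chalcone 6 and closes it by 6-endo oxa-Michael addition of the 2'-OH (O1–C2 bond) to the racemic flavanone 7, after which Pd(II) palladates C-3 of the enol/enamine of 7, syn-β-hydride elimination removes H-2 and O2 reoxidises Pd(0), so the reversible 6 ⇌ 7 pair is drained to the aromatic pyranone without any electrophilic halogen that could attack the free electron-rich phenol rings; the closest known reaction types are the amine-mediated Kabbe flavanone synthesis and the Pd(II)/DMSO/O2 α,β-dehydrogenation of chromanones, which to my knowledge have not been fused into one operation from a ketone and an aldehyde on unprotected polyphenolic partners.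

## Compound list

1 | 3-hydroxy-4,5-dimethoxybenzaldehyde | COc1cc(C=O)cc(O)c1OC | starting material
2 | 3-hydroxy-4,5-dimethoxyphenyl formate | COc1cc(OC=O)cc(O)c1OC | intermediate
3 | 4,5-dimethoxybenzene-1,3-diol | COc1cc(O)cc(O)c1OC | intermediate
4 | 1-(2,4-dihydroxy-5,6-dimethoxyphenyl)ethan-1-iminium chloride | CC(=[NH2+])c1c(O)cc(O)c(OC)c1OC.[Cl-] | intermediate
5 | 1-(2,4-dihydroxy-5,6-dimethoxyphenyl)ethan-1-one | CC(=O)c1c(O)cc(O)c(OC)c1OC | intermediate
6 | (E)-1-(2,4-dihydroxy-5,6-dimethoxyphenyl)-3-(3-hydroxy-4,5-dimethoxyphenyl)prop-2-en-1-one | COc1cc(/C=C/C(=O)c2c(O)cc(O)c(OC)c2OC)cc(O)c1OC | intermediate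
7 | (±)-7-hydroxy-2-(3-hydroxy-4,5-dimethoxyphenyl)-5,6-dimethoxychroman-4-one | COc1cc(C2CC(=O)c3c(OC)c(OC)c(O)cc3O2)cc(O)c1OC | intermediate
8 | 7-hydroxy-2-(3-hydroxy-4,5-dimethoxyphenyl)-5,6-dimethoxy-4H-chromen-4-one (7,5'-dihydroxy-5,6,3',4'-tetramethoxyflavone) | COc1cc(-c2cc(=O)c3c(OC)c(OC)c(O)cc3o2)cc(O)c1OC | target

## Step count and risks

Total step count: 3. Longest linear sequence: 3 (1 → 3 → 5 → 8; 1 is used a second time in step 3).

The three steps most likely to fail, in order:

**Step 3 (the proposed new step).** The risks are Pd-mediated oxidation of the free phenols, catalyst death by the amine, and incomplete condensation. The fallback sets out from 5 (with 1) and comes back at 8, using the classical two-stage sequence. Claisen–Schmidt condensation of 5 with 1 in KOH/EtOH–H2O at room temperature gives chalcone 6, which is isolated on acidification. Iodine-catalysed oxidative cyclisation of 6 (I2 10 mol %, DMSO, 120 °C, DMSO as terminal oxidant) then gives 8. This is established chemistry and makes no compound beyond the list (F0).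

**Step 2.** The risk is regiochemistry: some acylation between the two hydroxyls (C-2), which is also para to a methoxy group; I expect C-6 to be the major site but have not got a measured ratio for this substrate. The fallback sets out from 1 and comes back at 5 by blocking that position before the ring oxygen is made.
- Br2/NaOAc/AcOH brominates 1 ortho to the hydroxyl, between OH and CHO, to give 2-bromo-3-hydroxy-4,5-dimethoxybenzaldehyde F3.
- The same acid-catalysed H2O2 Dakin oxidation passes through 2-bromo-3-hydroxy-4,5-dimethoxyphenyl formate F4 to 2-bromo-4,5-dimethoxybenzene-1,3-diol F5, whose only free ring position is the desired one.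
- Hoesch acylation with MeCN then leads through 1-(3-bromo-2,4-dihydroxy-5,6-dimethoxyphenyl)ethan-1-iminium chloride F6 to 1-(3-bromo-2,4-dihydroxy-5,6-dimethoxyphenyl)ethan-1-one F7.
- Hydrogenolysis (H2, Pd/C, NaOAc, MeOH) removes the bromine and returns to 5.

**Step 1.** The risk is over-oxidation of the very electron-rich free diphenol by H2O2/acid, or ester formation instead of aryl migration. The fallback sets out from 1 and comes back at 3 by masking the phenol and changing the oxidant. Ac2O/pyridine gives 5-formyl-2,3-dimethoxyphenyl acetate F1. mCPBA in CH2Cl2 (Baeyer–Villiger) gives 5-(formyloxy)-2,3-dimethoxyphenyl acetate F2. K2CO3/MeOH then cleaves both esters to 3 once no oxidant is left.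

## Further compounds

F1 | step 1 | 5-formyl-2,3-dimethoxyphenyl acetate | CC(=O)Oc1cc(C=O)cc(OC)c1OC
F2 | step 1 | 5-(formyloxy)-2,3-dimethoxyphenyl acetate | CC(=O)Oc1cc(OC=O)cc(OC)c1OC
F3 | step 2 | 2-bromo-3-hydroxy-4,5-dimethoxybenzaldehyde | COc1cc(C=O)c(Br)c(O)c1OC
F4 | step 2 | 2-bromo-3-hydroxy-4,5-dimethoxyphenyl formate | COc1cc(OC=O)c(Br)c(O)c1OC
F5 | step 2 | 2-bromo-4,5-dimethoxybenzene-1,3-diol | COc1cc(O)c(Br)c(O)c1OC
F6 | step 2 | 1-(3-bromo-2,4-dihydroxy-5,6-dimethoxyphenyl)ethan-1-iminium chloride | CC(=[NH2+])c1c(O)c(Br)c(O)c(OC)c1OC.[Cl-]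
F7 | step 2 | 1-(3-bromo-2,4-dihydroxy-5,6-dimethoxyphenyl)ethan-1-one | CC(=O)c1c(O)c(Br)c(O)c(OC)c1OC
F0 | step 3 | none | none
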